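The pitfall is to carry an early capture ratio to the end of a run: in the cedar run, target over other capture product reads 6.29 at 0.200 h but 1.50 at 3.00 h.

Substrate gives intermediate; first nucleophile captures it to target, second nucleophile captures it to other capture product, and second nucleophile also attacks target to give over-reaction product.

| setting | cedar | alder | flask |
|---|---|---|---|
| substrate | 28 mM | 63 mM | 42 mM |
| first nucleophile | 33.6 mM | 33.6 mM | 33.6 mM |
| second nucleophile | 25.2 mM | 25.2 mM | 25.2 mM |
| remark | run made earlier | run made earlier |  |
| time |  |  | 3.0 h |

| run | time / h | target / % | other capture product / % |
|---|---|---|---|
| cedar | 0.200 | 44 | 7 |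
| cedar | 0.667 | 20 | 8 |
| cedar | 1.00 | 17 | 6 |
| cedar | 1.50 | 14 | 8 |
| cedar | 2.50 | 11 | 8 |
| cedar | 3.00 | 12 | 8 |
| alder | 0.200 | 38 | 21 |
| alder | 0.667 | 34 | 22 |
| alder | 1.00 | 36 | 21 |
| alder | 1.50 | 33 | 20 |
| alder | 2.50 | 33 | 21 |
| alder | 3.00 | 35 | 24 |

(readings scatter by 1.5 percentage points)

- the analysis behind the earlier runs scatters by 1.5 percentage points, standard deviation
- steps under discussion: second nucleophile + intermediate -> other capture product; second nucleophile + target -> over-reaction product; first nucleophile + intermediate -> target; substrate -> intermediate

- ratio of target to other capture product at 10 s
- ratio of target to other capture product at 3.0 h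
- which of target and other capture product there is more of at 3.0 h

Two chemists dispute the flask. The first holds to the selectivity factor: cedar had the same nucleophile charges as the flask, so the flask should keep a ratio near the early cedar reading of 6.29.

The second counts instead, taking capture as fast. When both free nucleophiles stand at zero, target plus over-reaction product equals the first nucleophile's fraction of the charge, 80.0% in the flask. Other capture product plus over-reaction product equals the second nucleophile's fraction, 60.0%. Over-reaction product cancels on subtraction, which leaves the capture margin, the first nucleophile's fraction minus the second's, 20.0% for the flask.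

The alder run tests it: the margin there is 13.3%, and the readings at 1.50 h differ by 13 percentage points, each with scatter 1.5 points. Cedar lies outside the count, since its first nucleophile, the charge being 120% of substrate, is more than the substrate. In the flask the charge of first nucleophile is larger than that of second nucleophile, so the margin is positive and the second chemist expects target ahead.

The forecast takes the second side: “The data point to stoichiometric exhaustion”. It gives 14.5 at 10 s, 2 at 3.0 h, and target ahead.

The flask gives 2.17 at 3.0 h, with target ahead, 37.1% against 17.1%: a gap of 20 points with first nucleophile at 0% and second at 0%. The selectivity view keeps the first seconds: the ratio is 17.4 at 10 s, higher than at the end.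

    second nucleophile + intermediate → other capture product (k = 63.0 L mol⁻¹ min⁻¹)
    second nucleophile + target → over-reaction product (k = 5.20 L mol⁻¹ min⁻¹)
    first nucleophile + intermediate → target (k = 840 L mol⁻¹ min⁻¹)
    substrate → intermediate (k = 0.190 min⁻¹)

A neighbouring flask charged with 6.3 mM of second nucleophile has a margin of 65.0%. Both its nucleophiles stand at 0% by 3.0 h, with target at 69.6% and other capture product at 4.61%, a gap of 65 points.

(The numbers in the tables are calculated for substances that don't exist, noise included.)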